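**Retrosynthetic overview**

- The target is (3S,6R)-8'-apo-ε-carotene-3,8'-diol (carotenoid numbering). The C30 chain is cut at C11=C12 (Wittig) into a ring-bearing C15 dienal (C1–C11) and a C15 ester phosphonium salt (C12–C8') made from the C10 trienedial and a C5 phosphonate; the ester is reduced last.
- The dienal comes from (3S,6R)-3-hydroxy-α-ionone by two-carbon homologation, and the ionone from a bicyclic lactol by Wittig olefination at C7.
- Feature used: in the cyclohexene ring (C1 gem-dimethyl, C2H2, C3 carbinol, C4=C5, C6 methine) O3 and C7 are cis-1,4. They can therefore be tied as an O3–C7(=O) lactone, and that 2-oxabicyclo[2.2.2]oct-5-en-3-one is the [4+2] adduct of a 4-methyl-2-pyrone (C3–C7) and isobutene (C1, C2).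
- Ring order: the carbocycle is the only ring made (step 5, bonds C1–C6 and C2–C3). Its π-face is set by a p-tolylsulfinyl group on the pyrone; sulfur is then removed at the locked bridgehead and the bridge is opened.
- The pyrone is built from ethyl 3-methylbut-2-enoate; the sulfinyl group is transferred from menthyl p-toluenesulfinate (Andersen method) rather than by asymmetric oxidation of a diaryl-type sulfide, which would be unreliable.

Key step: step 5

Remark (assumption): the sulfoxide is taken to react through the conformer whose sulfur lone pair eclipses the 4-methyl group, so that p-tolyl blocks one face; the enantiomer of the sulfinate ester in step 4 that leads to the (3S,6R) ring is chosen by trial.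

**Route**

Step 1
Reactants: 1 ethyl 3-methylbut-2-enoate; 2 tert-butoxybis(dimethylamino)methane
Product: 3 ethyl (2E,4E)-5-(dimethylamino)-3-methylpenta-2,4-dienoate
Conditions: 2 (1.5 equiv), neat, 120 °C, 16 h, t-BuOH and Me2NH distilled off; vacuum distillation
Reagents that add atoms: none
Why: Vinylogous aminomethylenation: the reagent ionises to tert-butoxide and a formamidinium ion, the γ-methyl of the enoate is deprotonated reversibly and condensed, and the fully conjugated push–pull dienamine should accumulate as the thermodynamic product.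

Step 2
Reactants: 3 ethyl (2E,4E)-5-(dimethylamino)-3-methylpenta-2,4-dienoate
Product: 5 4-methyl-2H-pyran-2-one, via ethyl (2Z,4E)-5-hydroxy-3-methylpenta-2,4-dienoate 4 (not isolated)
Conditions: AcOH, 6 M aq. HCl, 100 °C, 3 h
Reagents that add atoms: water, O
Why: Enamine hydrolysis followed by lactonisation: acid unmasks the δ-enol, the push–pull C2=C3 bond equilibrates to the 2Z isomer and the enol oxygen closes on the ester with loss of ethanol to give the 2-pyrone.

Step 3
Reactants: 5 4-methyl-2H-pyran-2-one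
Product: 7 3-bromo-4-methyl-2H-pyran-2-one, via 3,6-dibromo-4-methyl-3,6-dihydro-2H-pyran-2-one 6 (not isolated)
Conditions: Br2 (1.05 equiv), CH2Cl2, 0 °C to rt; then Et3N (1.5 equiv), 0 °C
Reagents that add atoms: bromine, BrBr
Why: Electrophilic bromination by addition–elimination, the established access to 3-bromo-2-pyrones: attack at C3 gives a tertiary cation stabilised by the ring oxygen, bromide adds at C6 and Et3N induces 1,4-loss of HBr.

Step 4
Reactants: 7 3-bromo-4-methyl-2H-pyran-2-one; 8 menthyl 4-methylbenzenesulfinate (crystalline diastereomer, as a single enantiomer)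
Product: 10 4-methyl-3-(4-methylbenzenesulfinyl)-2H-pyran-2-one, via lithium methyl(4-methyl-2-oxo-2H-pyran-3-yl)cuprate 9 (not isolated)
Conditions: Me2CuLi (from MeLi and CuI, 1.1 equiv), THF/Et2O, −78 °C, 20 min; then 8, −78 to −30 °C; aq. NH4Cl
Reagents that add atoms: none
Why: Bromine–copper exchange to the 3-cuprio-2-pyrone followed by Andersen sulfinylation: the organocopper displaces menthoxide at sulfur with inversion, so the sulfur stereocentre of 8 is transferred intact.

Step 5
Reactants: 10 4-methyl-3-(4-methylbenzenesulfinyl)-2H-pyran-2-one; 11 2-methylpropene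
Product: 12 (1S,4S)-5,8,8-trimethyl-4-(4-methylbenzenesulfinyl)-2-oxabicyclo[2.2.2]oct-5-en-3-one
Conditions: 11 (30 equiv, condensed), 2,6-di-tert-butyl-4-methylpyridine (2 mol%), CH2Cl2, 12 kbar, 25 °C, 5 d; vent, chromatography below 25 °C
Reagents that add atoms: none
Why: Proposed new method: an asynchronous inverse-electron-demand [4+2] cycloaddition in which the nucleophilic CH2 terminus of isobutene bonds first to the electrophilic O-bearing pyrone carbon C6 and the developing tertiary cationic carbon then closes onto the sulfinyl-bearing C3, whose negative charge is stabilised by the lactone carbonyl and the sulfinyl group; the closest known reaction type is the cycloaddition of 3-sulfinyl- and 3-bromo-2-pyrones with enol ethers and ketene acetals, and the high-pressure addition of 2-pyrones to simple alkenes, which give isolable 2-oxabicyclo[2.2.2]octenones. The cyclohexene ring (C1–C6) is closed by this intermolecular [4+2] mode, forming C1–C6 and C2–C3 across the diene termini while the lactone C(=O)–O stays as the two-atom bridge. The two bridgehead stereocentres are coupled by the bridge, so only the π-face matters: with the sulfur lone pair next to the 4-methyl group to avoid allylic strain, p-tolyl shields one face and isobutene should add to the face carrying the sulfinyl oxygen; the sulfoxide is used as whichever enantiomer gives the (1S,4S) adduct. Regioselectivity follows the pyrone LUMO (largest coefficient at C6) and the Markovnikov polarisation of isobutene, and there is no endo/exo question because each dienophile carbon carries two identical substituents. The strongly negative activation volume should allow reaction at 25 °C, below the temperature of cycloreversion or CO2 extrusion, and the hindered pyridine suppresses acid-initiated oligomerisation of the alkene.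

Step 6
Reactants: 12 (1S,4S)-5,8,8-trimethyl-4-(4-methylbenzenesulfinyl)-2-oxabicyclo[2.2.2]oct-5-en-3-one
Product: 13 (1S,4S)-5,8,8-trimethyl-4-[(4-methylphenyl)sulfanyl]-2-oxabicyclo[2.2.2]oct-5-en-3-one
Conditions: NaI (3 equiv), (CF3CO)2O (1.5 equiv), acetone, −40 to −10 °C; aq. Na2S2O3/NaHCO3
Reagents that add atoms: none
Why: Sulfoxide deoxygenation by O-acylation and iodide reduction; there is no α-hydrogen for a Pummerer pathway and the bridgehead cannot ionise, so lactone, alkene and both carbon stereocentres should be untouched.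

Step 7
Reactants: 13 (1S,4S)-5,8,8-trimethyl-4-[(4-methylphenyl)sulfanyl]-2-oxabicyclo[2.2.2]oct-5-en-3-one
Product: 14 (1S,4R)-5,8,8-trimethyl-2-oxabicyclo[2.2.2]oct-5-en-3-one
Conditions: Bu3SnH (3 equiv), AIBN (0.3 equiv, in portions), PhH, 80 °C, 2–4 h; aq. KF
Reagents that add atoms: none
Why: Radical chain desulfurisation (homolytic substitution at sulfur by the stannyl radical): the bridgehead radical is pyramidal and locked by the bicycle, so hydrogen is delivered where sulfur left (retention at C6), and Bredt strain keeps the C4=C5 bond out of conjugation.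

Step 8
Reactants: 14 (1S,4R)-5,8,8-trimethyl-2-oxabicyclo[2.2.2]oct-5-en-3-one
Product: 15 (1S,4R)-5,8,8-trimethyl-2-oxabicyclo[2.2.2]oct-5-en-3-ol (mixture of C3 epimers)
Conditions: i-Bu2AlH (1.15 equiv), CH2Cl2, −78 °C; MeOH, aq. KNaC4H4O6 (potassium sodium tartrate)
Reagents that add atoms: none
Why: Partial reduction of a lactone with i-Bu2AlH stops at the aluminium hemiacetal at −78 °C and gives the lactol on work-up; the new anomeric centre is lost in step 9.

Step 9
Reactants: 15 (1S,4R)-5,8,8-trimethyl-2-oxabicyclo[2.2.2]oct-5-en-3-ol; 16 1-(triphenylphosphoranylidene)propan-2-one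
Product: 18 (3E)-4-[(1R,4S)-4-hydroxy-2,6,6-trimethylcyclohex-2-en-1-yl]but-3-en-2-one, via (1R,4S)-4-hydroxy-2,6,6-trimethylcyclohex-2-ene-1-carbaldehyde 17 (not isolated)
Conditions: 16 (2.5 equiv), PhMe, 90 °C, 36 h
Reagents that add atoms: none
Why: Wittig olefination of a lactol through its open hydroxy-aldehyde tautomer with a neutral stabilised ylide, which is E-selective and not basic enough to enolise the β,γ-unsaturated aldehyde, so C6 should keep its configuration and the alkene should stay at C4=C5.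

Step 10
Reactants: 18 (3E)-4-[(1R,4S)-4-hydroxy-2,6,6-trimethylcyclohex-2-en-1-yl]but-3-en-2-one; 19 diethyl (cyanomethyl)phosphonate
Product: 20 (2E,4E)-5-[(1R,4S)-4-hydroxy-2,6,6-trimethylcyclohex-2-en-1-yl]-3-methylpenta-2,4-dienenitrile
Conditions: 19 (2.5 equiv), NaH (2.4 equiv), THF, 0 °C; then 18, 0 °C to rt; chromatography (9Z isomer removed)
Reagents that add atoms: none
Why: Horner–Wadsworth–Emmons olefination of the methyl ketone; the phosphonate anion is too weak a base to deprotonate the free hydroxyl or C6–H, and the 9E nitrile should predominate.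

Step 11
Reactants: 20 (2E,4E)-5-[(1R,4S)-4-hydroxy-2,6,6-trimethylcyclohex-2-en-1-yl]-3-methylpenta-2,4-dienenitrile
Product: 22 (2E,4E)-5-[(1R,4S)-4-hydroxy-2,6,6-trimethylcyclohex-2-en-1-yl]-3-methylpenta-2,4-dienal, via (2E,4E)-5-[(1R,4S)-4-hydroxy-2,6,6-trimethylcyclohex-2-en-1-yl]-3-methylpenta-2,4-dien-1-imine 21 (not isolated)
Conditions: i-Bu2AlH (2.5 equiv), CH2Cl2, −78 to −40 °C; aq. KNaC4H4O6, then wet SiO2, 0 °C
Reagents that add atoms: water, O
Why: Nitrile-to-aldehyde reduction: i-Bu2AlH adds once to give an aluminium aldimine that is hydrolysed on wet silica, a work-up mild enough to spare the acid-sensitive allylic C3 alcohol.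

Step 12
Reactants: 23 ethyl (2E)-2-methylbut-2-enoate
Product: 24 ethyl (2E)-4-bromo-2-methylbut-2-enoate
Conditions: NBS (1.05 equiv), AIBN (2 mol%), PhCF3, 85 °C; fractional distillation
Reagents that add atoms: N-bromosuccinimide, O=C1CCC(=O)N1Br
Why: Wohl–Ziegler allylic bromination: the delocalised allyl radical from the γ-methyl is brominated at the terminus so that the conjugated enoate is kept; the minor 2-(bromomethyl) isomer is removed by distillation.

Step 13
Reactants: 24 ethyl (2E)-4-bromo-2-methylbut-2-enoate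
Product: 25 ethyl (2E)-4-(diethoxyphosphoryl)-2-methylbut-2-enoate
Conditions: P(OEt)3 (1.2 equiv), neat, 130 °C, EtBr distilled off
Reagents that add atoms: triethyl phosphite, CCOP(OCC)OCC
Why: Michaelis–Arbuzov reaction of a primary allylic bromide, driven by loss of bromoethane.

Step 14
Reactants: 25 ethyl (2E)-4-(diethoxyphosphoryl)-2-methylbut-2-enoate; 26 (2E,4E,6E)-2,7-dimethylocta-2,4,6-trienedial
Product: 27 ethyl (2E,4E,6E,8E,10E)-2,6,11-trimethyl-12-oxododeca-2,4,6,8,10-pentaenoate
Conditions: 25, NaH (1.0 equiv), THF, 0 °C; added slowly to 26 (3 equiv), THF, 0 °C to rt; excess 26 recovered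
Reagents that add atoms: none
Why: Vinylogous Horner–Wadsworth–Emmons olefination at one aldehyde of the symmetrical dialdehyde, E-selective; inverse addition to excess dialdehyde limits double olefination.

Step 15
Reactants: 27 ethyl (2E,4E,6E,8E,10E)-2,6,11-trimethyl-12-oxododeca-2,4,6,8,10-pentaenoate
Product: 28 ethyl (2E,4E,6E,8E,10E)-12-hydroxy-2,6,11-trimethyldodeca-2,4,6,8,10-pentaenoate
Conditions: NaBH4 (1 equiv), EtOH/THF, 0 °C
Reagents that add atoms: none
Why: Chemoselective 1,2-reduction of the aldehyde by borohydride; the conjugated ester is inert at 0 °C.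

Step 16
Reactants: 28 ethyl (2E,4E,6E,8E,10E)-12-hydroxy-2,6,11-trimethyldodeca-2,4,6,8,10-pentaenoate
Product: 29 [(2E,4E,6E,8E,10E)-12-ethoxy-2,7,11-trimethyl-12-oxododeca-2,4,6,8,10-pentaen-1-yl]triphenylphosphonium bromide
Conditions: Ph3P·HBr (1.05 equiv), MeOH/CH2Cl2, 0 °C to rt, dark; precipitation from EtOAc/Et2O
Reagents that add atoms: triphenylphosphine hydrobromide, [Br-].c1ccc(cc1)[PH+](c1ccccc1)c1ccccc1
Why: Phosphonium salt formation from a polyenic allylic alcohol (acid-promoted allylic substitution); PPh3 attacks the primary terminus, which keeps the polyene conjugated with the ester.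

Step 17
Reactants: 22 (2E,4E)-5-[(1R,4S)-4-hydroxy-2,6,6-trimethylcyclohex-2-en-1-yl]-3-methylpenta-2,4-dienal; 29 [(2E,4E,6E,8E,10E)-12-ethoxy-2,7,11-trimethyl-12-oxododeca-2,4,6,8,10-pentaen-1-yl]triphenylphosphonium bromide
Product: 31 ethyl (3S,6R)-3-hydroxy-8'-apo-ε-caroten-8'-oate (all-E), via ethyl (3S,6R,11Z)-3-hydroxy-8'-apo-ε-caroten-8'-oate 30 (not isolated)
Conditions: 1,2-epoxybutane/EtOH (1:1), 75 °C, 20 h, Ar, dark; then n-heptane, 90 °C, 4 h; crystallisation
Reagents that add atoms: none
Why: Wittig olefination with the ester-stabilised polyenyl ylide generated by the epoxide method (no strong base, free hydroxyl tolerated); C11=C12 should form mainly E, and the sterically hindered 11Z isomer is converted to all-E by heating (thermal Z-to-E isomerisation).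

Step 18
Reactants: 31 ethyl (3S,6R)-3-hydroxy-8'-apo-ε-caroten-8'-oate
Product: 32 (3S,6R)-8'-apo-ε-carotene-3,8'-diol
Conditions: i-Bu2AlH (4 equiv), CH2Cl2, −78 to −30 °C, Ar, dark; aq. KNaC4H4O6; crystallisation
Reagents that add atoms: none
Why: 1,2-Reduction of the conjugated ester to the primary allylic alcohol by excess i-Bu2AlH at low temperature, without conjugate reduction of the polyene; both stereocentres are remote and unaffected.

**Compound list**

1 | ethyl 3-methylbut-2-enoate | CCOC(=O)C=C(C)C | starting material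
2 | tert-butoxybis(dimethylamino)methane | CC(C)(C)OC(N(C)C)N(C)C | starting material
3 | ethyl (2E,4E)-5-(dimethylamino)-3-methylpenta-2,4-dienoate | CCOC(=O)/C=C(C)/C=C/N(C)C | intermediate
4 | ethyl (2Z,4E)-5-hydroxy-3-methylpenta-2,4-dienoate | CCOC(=O)/C=C(C)\C=C\O | intermediate
5 | 4-methyl-2H-pyran-2-one | CC1=CC(=O)OC=C1 | intermediate
6 | 3,6-dibromo-4-methyl-3,6-dihydro-2H-pyran-2-one | CC1=CC(Br)OC(=O)C1Br | intermediate
7 | 3-bromo-4-methyl-2H-pyran-2-one | CC1=C(Br)C(=O)OC=C1 | intermediate
8 | menthyl 4-methylbenzenesulfinate (one enantiomer of the crystalline diastereomer; its stereocentres, and that at sulfur in 10, 12 and F1, are left unspecified in the SMILES) | CC1CCC(C(C1)OS(=O)c1ccc(C)cc1)C(C)C | starting material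
9 | lithium methyl(4-methyl-2-oxo-2H-pyran-3-yl)cuprate | [Li+].C[Cu-]C1=C(C)C=COC1=O | intermediate
10 | 4-methyl-3-(4-methylbenzenesulfinyl)-2H-pyran-2-one | O=C1OC=CC(C)=C1S(=O)c1ccc(C)cc1 | intermediate
11 | 2-methylpropene | CC(C)=C | starting material
12 | (1S,4S)-5,8,8-trimethyl-4-(4-methylbenzenesulfinyl)-2-oxabicyclo[2.2.2]oct-5-en-3-one | CC1=C[C@@H]2CC(C)(C)[C@]1(C(=O)O2)S(=O)c1ccc(C)cc1 | intermediate
13 | (1S,4S)-5,8,8-trimethyl-4-[(4-methylphenyl)sulfanyl]-2-oxabicyclo[2.2.2]oct-5-en-3-one | CC1=C[C@@H]2CC(C)(C)[C@]1(C(=O)O2)Sc1ccc(C)cc1 | intermediate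
14 | (1S,4R)-5,8,8-trimethyl-2-oxabicyclo[2.2.2]oct-5-en-3-one | CC1=C[C@@H]2CC(C)(C)[C@H]1C(=O)O2 | intermediate
15 | (1S,4R)-5,8,8-trimethyl-2-oxabicyclo[2.2.2]oct-5-en-3-ol (C3 epimers) | CC1=C[C@@H]2CC(C)(C)[C@H]1C(O)O2 | intermediate
16 | 1-(triphenylphosphoranylidene)propan-2-one | CC(=O)C=P(c1ccccc1)(c1ccccc1)c1ccccc1 | starting material
17 | (1R,4S)-4-hydroxy-2,6,6-trimethylcyclohex-2-ene-1-carbaldehyde | CC1=C[C@@H](O)CC(C)(C)[C@H]1C=O | intermediate
18 | (3E)-4-[(1R,4S)-4-hydroxy-2,6,6-trimethylcyclohex-2-en-1-yl]but-3-en-2-one | CC1=C[C@@H](O)CC(C)(C)[C@H]1/C=C/C(C)=O | intermediate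
19 | diethyl (cyanomethyl)phosphonate | CCOP(=O)(CC#N)OCC | starting material
20 | (2E,4E)-5-[(1R,4S)-4-hydroxy-2,6,6-trimethylcyclohex-2-en-1-yl]-3-methylpenta-2,4-dienenitrile | CC1=C[C@@H](O)CC(C)(C)[C@H]1/C=C/C(C)=C/C#N | intermediate
21 | (2E,4E)-5-[(1R,4S)-4-hydroxy-2,6,6-trimethylcyclohex-2-en-1-yl]-3-methylpenta-2,4-dien-1-imine | CC1=C[C@@H](O)CC(C)(C)[C@H]1/C=C/C(C)=C/C=N | intermediate
22 | (2E,4E)-5-[(1R,4S)-4-hydroxy-2,6,6-trimethylcyclohex-2-en-1-yl]-3-methylpenta-2,4-dienal | CC1=C[C@@H](O)CC(C)(C)[C@H]1/C=C/C(C)=C/C=O | intermediate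
23 | ethyl (2E)-2-methylbut-2-enoate | CCOC(=O)/C(C)=C/C | starting material
24 | ethyl (2E)-4-bromo-2-methylbut-2-enoate | CCOC(=O)/C(C)=C/CBr | intermediate
25 | ethyl (2E)-4-(diethoxyphosphoryl)-2-methylbut-2-enoate | CCOC(=O)/C(C)=C/CP(=O)(OCC)OCC | intermediate
26 | (2E,4E,6E)-2,7-dimethylocta-2,4,6-trienedial | O=C/C(C)=C/C=C/C=C(C)/C=O | starting material
27 | ethyl (2E,4E,6E,8E,10E)-2,6,11-trimethyl-12-oxododeca-2,4,6,8,10-pentaenoate | CCOC(=O)/C(C)=C/C=C/C(C)=C/C=C/C=C(C)/C=O | intermediate
28 | ethyl (2E,4E,6E,8E,10E)-12-hydroxy-2,6,11-trimethyldodeca-2,4,6,8,10-pentaenoate | CCOC(=O)/C(C)=C/C=C/C(C)=C/C=C/C=C(C)/CO | intermediate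
29 | [(2E,4E,6E,8E,10E)-12-ethoxy-2,7,11-trimethyl-12-oxododeca-2,4,6,8,10-pentaen-1-yl]triphenylphosphonium bromide | CCOC(=O)/C(C)=C/C=C/C(C)=C/C=C/C=C(C)/C[P+](c1ccccc1)(c1ccccc1)c1ccccc1.[Br-] | intermediate
30 | ethyl (3S,6R,11Z)-3-hydroxy-8'-apo-ε-caroten-8'-oate | CC1=C[C@@H](O)CC(C)(C)[C@H]1/C=C/C(C)=C/C=C\C(C)=C\C=C\C=C(C)\C=C\C=C(/C)C(=O)OCC | intermediate
31 | ethyl (3S,6R)-3-hydroxy-8'-apo-ε-caroten-8'-oate, all-E; ethyl (2E,4E,6E,8E,10E,12E,14E,16E)-17-[(1R,4S)-4-hydroxy-2,6,6-trimethylcyclohex-2-en-1-yl]-2,6,11,15-tetramethylheptadeca-2,4,6,8,10,12,14,16-octaenoate | CC1=C[C@@H](O)CC(C)(C)[C@H]1/C=C/C(C)=C/C=C/C(C)=C/C=C/C=C(C)/C=C/C=C(\C)C(=O)OCC | intermediate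
32 | (3S,6R)-8'-apo-ε-carotene-3,8'-diol; (2E,4E,6E,8E,10E,12E,14E,16E)-17-[(1R,4S)-4-hydroxy-2,6,6-trimethylcyclohex-2-en-1-yl]-2,6,11,15-tetramethylheptadeca-2,4,6,8,10,12,14,16-octaen-1-ol | CC1=C[C@@H](O)CC(C)(C)[C@H]1/C=C/C(C)=C/C=C/C(C)=C/C=C/C=C(C)/C=C/C=C(\C)CO | target

**Step count**

Total step count: 18. Longest linear sequence: 13 steps (steps 1–11, 17 and 18).

**Steps most likely to fail**

1. Step 5 (Proposed new method). Isobutene may not engage the hindered, methyl-deactivated pyrone at all; the first C–C bond may form without ring closure (ene-type hydrogen transfer or cationic oligomerisation of the alkene); or the two π-faces may be poorly discriminated. The fallback sets out from 10 and returns at 14. Pyrone 10, of the handedness that delivers the (1S,4R) adduct, would be combined at ambient pressure in CH2Cl2 with 1,1-dimethoxyethene, the established partner class for 3-sulfinyl-2-pyrones, to give (1S,4R)-8,8-dimethoxy-5-methyl-4-(4-methylbenzenesulfinyl)-2-oxabicyclo[2.2.2]oct-5-en-3-one F1. Deoxygenation with NaI/(CF3CO)2O would give (1S,4R)-8,8-dimethoxy-5-methyl-4-[(4-methylphenyl)sulfanyl]-2-oxabicyclo[2.2.2]oct-5-en-3-one F2, and Bu3SnH/AIBN would give (1S,4S)-8,8-dimethoxy-5-methyl-2-oxabicyclo[2.2.2]oct-5-en-3-one F3. Mild ketal hydrolysis (oxalic acid on wet SiO2) would release (1S,4S)-5-methyl-2-oxabicyclo[2.2.2]oct-5-ene-3,8-dione F4, whose ketone cannot enolise toward the bridgehead. Geminal dimethylation of that ketone with Me2TiCl2 (Reetz conditions, CH2Cl2, −30 °C) would then install the C1 methyl groups and rejoin the route at 14. The dimethylation is the weak point of this fallback, because it passes through a cation next to the bridgehead.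

2. Step 9. Olefination of the hindered, largely lactol-masked aldehyde may be slow, and prolonged heating may allow epimerisation at C6 or migration of the C4=C5 bond into conjugation. The fallback sets out from 14 and returns at 18. Lactone 14 would be opened with MeONHMe·HCl/Me3Al (CH2Cl2, 0 °C) to (1R,4S)-4-hydroxy-N-methoxy-N,2,6,6-tetramethylcyclohex-2-ene-1-carboxamide F5 and silylated (t-BuMe2SiCl, imidazole, DMF) to (1R,4S)-4-[tert-butyl(dimethyl)silyl]oxy-N-methoxy-N,2,6,6-tetramethylcyclohex-2-ene-1-carboxamide F6. Reduction with i-Bu2AlH at −78 °C would give the free, O-protected aldehyde (1R,4S)-4-[tert-butyl(dimethyl)silyl]oxy-2,6,6-trimethylcyclohex-2-ene-1-carbaldehyde F7, which is olefinated at once with 16 (PhMe, 60 °C) to (3E)-4-[(1R,4S)-4-[tert-butyl(dimethyl)silyl]oxy-2,6,6-trimethylcyclohex-2-en-1-yl]but-3-en-2-one F8. Bu4NF in THF then returns to 18.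

3. Step 7. The radical chain may propagate poorly because the bridgehead radical gains no stabilisation from the orthogonal carbonyl, and extended heating of the congested bicycle may cause cycloreversion or loss of CO2. The fallback sets out from 12 and returns at 14, skipping step 6: hydrogenolytic desulfurisation of the sulfoxide itself with acetone-deactivated Raney Ni in EtOH at 0 °C to rt, which cleaves both C–S bonds at low temperature. This fallback makes no new compound (F0).

**Further compounds**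

F1 | step 5 | (1S,4R)-8,8-dimethoxy-5-methyl-4-(4-methylbenzenesulfinyl)-2-oxabicyclo[2.2.2]oct-5-en-3-one | CC1=C[C@@H]2CC(OC)(OC)[C@]1(C(=O)O2)S(=O)c1ccc(C)cc1
F2 | step 5 | (1S,4R)-8,8-dimethoxy-5-methyl-4-[(4-methylphenyl)sulfanyl]-2-oxabicyclo[2.2.2]oct-5-en-3-one | CC1=C[C@@H]2CC(OC)(OC)[C@]1(C(=O)O2)Sc1ccc(C)cc1
F3 | step 5 | (1S,4S)-8,8-dimethoxy-5-methyl-2-oxabicyclo[2.2.2]oct-5-en-3-one | CC1=C[C@@H]2CC(OC)(OC)[C@H]1C(=O)O2
F4 | step 5 | (1S,4S)-5-methyl-2-oxabicyclo[2.2.2]oct-5-ene-3,8-dione | CC1=C[C@@H]2CC(=O)[C@H]1C(=O)O2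
F5 | step 9 | (1R,4S)-4-hydroxy-N-methoxy-N,2,6,6-tetramethylcyclohex-2-ene-1-carboxamide | CC1=C[C@@H](O)CC(C)(C)[C@H]1C(=O)N(C)OC
F6 | step 9 | (1R,4S)-4-[tert-butyl(dimethyl)silyl]oxy-N-methoxy-N,2,6,6-tetramethylcyclohex-2-ene-1-carboxamide | CC1=C[C@@H](O[Si](C)(C)C(C)(C)C)CC(C)(C)[C@H]1C(=O)N(C)OC
F7 | step 9 | (1R,4S)-4-[tert-butyl(dimethyl)silyl]oxy-2,6,6-trimethylcyclohex-2-ene-1-carbaldehyde | CC1=C[C@@H](O[Si](C)(C)C(C)(C)C)CC(C)(C)[C@H]1C=O
F8 | step 9 | (3E)-4-[(1R,4S)-4-[tert-butyl(dimethyl)silyl]oxy-2,6,6-trimethylcyclohex-2-en-1-yl]but-3-en-2-one | CC1=C[C@@H](O[Si](C)(C)C(C)(C)C)CC(C)(C)[C@H]1/C=C/C(C)=O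
F0 | step 7 | none | none
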